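Ring numbering used throughout: rings A and C are the benzo and pyranone rings of the chromen-4-one (O1, C2, C3, C4, C4a, C5–C8, C8a). Ring B is the aryl group on C3 and ring D the dimethylpyran fused to it; together they are numbered as a 2H-chromene (O1, C2, C3, C4, C4a, C5–C8, C8a, marked "of the chromene" where needed). For ring B alone, C1' = chromene C6, C2' = C5, C3' = C4a, C4' = C8a, C5' = C8, C6' = C7.

## Analysis of the target

The target is an isoflavone: a 7-hydroxy-4H-chromen-4-one (rings A and C) that carries at C3 an aryl ring B, which is fused to a 2,2-dimethyl-2H-pyran (ring D). Rings B and D therefore form a 5-hydroxy-8-methoxy-2,2-dimethyl-2H-chromene bonded through its C6. There is no stereocenter; the only geometric element is the cis C3=C4 double bond locked in ring D. Ring B carries five substituents, the bond from C3 of the chromone to ring B is flanked by a free hydroxyl, and the 5-OH/8-OMe pair is a hydroquinone monoether that oxidises easily to a quinone. The chromene double bond is an electron-rich styrene that suffers under strong acid, hydrogenation and electrophilic oxidants, and the pyranone opens at C2 under hot hydroxide or alkoxide. The difficulty is to join this hindered, acid- and oxidation-sensitive ring B/D unit to the chromone without Friedel–Crafts or oxidative steps, keeping two phenols distinct from one methyl ether. The strategy rests on how ring A is attached: only through O1–C8a and C4–C4a, on two adjacent carbons, which is the bonding pattern an aryne leaves behind. C5 bears only hydrogen, so it can hold a chlorine during the annulation to decide which aryne carbon receives the oxygen.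

## Retrosynthetic reasoning

Target 19 is traced back to the bis-MOM ether 18. Both phenols have to be masked because a free phenol would add to an aryne and protonate an aryl anion. The same acetal is chosen for both so that one mild acid treatment at the end releases them; the forward step must leave the chromene double bond intact.

Compound 18 is traced back to its 5-chloro derivative 17. The C5–H bond is exchanged for C5–Cl because the aryne needs a polarising group next to the triple bond, and C5 is the one position where such a group ends up after annulation. Chlorine is small, strongly inductive, slower than bromine to leave from an adjacent aryl anion, and still removable by palladium catalysis. The forward reduction must not touch the two conjugated double bonds.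

Compound 17 is cut at O1–C8a and C4–C4a, the only two bonds that hold ring A. This gives the enol 15, which already contains rings B and D together with C2, C3 and C4, and the aryne 16, released from the silyl triflate 7. Cutting here rather than at the C3–aryl bond or inside ring B keeps the sensitive ring B/D unit in one piece and reduces ring A to a simple benzene derivative. Both bonds form under neutral fluoride conditions, with no acid near the chromene. The forward reaction has to add the enolate through oxygen, at the aryne carbon remote from chlorine, and close ring C by attack of the aryl anion on the ester.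

The silyl triflate 7 is traced back through the phenolate 6 and the silyl ether 5 to the bromophenol 4. The C–Si bond comes from a silyl group moving from oxygen to the carbon that held bromine, and the O–S bond from triflation of the phenolate so formed. The halogens of 4 are introduced one after the other ortho to the free hydroxyl of 2 (by way of 3), and 2 is the mono-MOM ether of hydroquinone 1. The para oxygen of 1 becomes the C7 oxygen of the target.

The enol 15 is cut at the bond between its formyl carbon and the α-carbon and at the bond from the α-carbon to ring B. This leads to aldehyde 13 and ethyl diazoacetate 14: the aldehyde carbon becomes C2 of the chromone, the diazo carbon becomes C3, and ring B migrates from one to the other. The enol is thus obtained in one step from an aldehyde, with no arylacetic ester to prepare.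

Aldehyde 13 is traced back to the phenol 12, and ring D of 12 to the propargyl ether 10 by way of the allenylphenol 11; the O1–C2 and C4–C4a bonds of the chromene arise from an ether formation and a Claisen rearrangement. Ether 10 comes from benzaldehyde 8 and the propargylic chloride 9. Compound 8 already carries the three oxygens of ring B in the right places, and its aldehyde carbon is the future C2.

## Alternatives that were turned down

Alternative 1: Ring B is built instead of bought. It is cut into a vinylketene, formed from a diazoketone by a photochemical Wolff shift (C1'–C6'), and a silyloxyalkyne that carries the prenyl group. Cycloaddition (C3'–C4' and C1'–C2') gives a cyclobutenone, which opens and recloses (C4'–C5') to the resorcinol monosilyl ether A1, 3-[4-hydroxy-5-methoxy-3-(3-methylbut-2-en-1-yl)-2-(triisopropylsilyloxy)phenyl]-7-(triisopropylsilyloxy)-4H-chromen-4-one.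
- For: the connectivity of the two partners places every substituent of the pentasubstituted ring, and the free 4'-OH sits next to the prenyl group, ready for ring D. This benzannulation is a known reaction type, so on precedent it is stronger than the chosen key step.
- Against: the diazo carbon carries a chromone, itself a light-absorbing enone, so the irradiation has to discriminate between two chromophores. Both partners need several steps each. After A1, ring D still has to be closed by oxidative cyclisation on a very electron-rich ring, and two silyl ethers removed.
- Comparison: the chosen strategy buys ring B with its oxygen pattern, closes ring D thermally before the chromone exists, and needs fewer steps.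

Alternative 2: Ring B is again assembled, here by a Dötz benzannulation. A methoxycarbene complex of zerovalent chromium built on a dihydropyran, an alkynyl chromone and one carbonyl ligand combine (C5'–C6', C1'–C2', C2'–C3') to give A2, 7-[(tert-butyldimethylsilyl)oxy]-3-(5-hydroxy-8-methoxy-2,2-dimethylchroman-6-yl)-4H-chromen-4-one.
- For: the phenol and the methyl ether of ring B are differentiated by the mechanism itself (hydroxyl from the carbonyl ligand, methoxy from the carbene), so ring B needs no protecting group, and the regiochemistry follows from the size of the alkyne substituent. On these two points and on precedent it is stronger than the chosen route.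
- Against: the metal is used stoichiometrically, and the alkyne sits on C3 of a Michael-accepting chromone. Above all, A2 has ring D at the chroman oxidation level, so the C3=C4 bond would have to be introduced late by benzylic dehydrogenation with a quinone-type oxidant, on a free hydroquinone monoether that such oxidants convert to a quinone. Extra protection steps follow.
- Comparison: the chosen strategy has ring D at the right oxidation level from step 6 and has no oxidation after that.

Alternative 3: Ring C is cut at C3–C4 and O1–C2. An acetyl-protected salicyloyl chloride (ring A) acylates the β-carbon of a styryl enamine of the ring B/D unit; after deacetylation the ring A phenoxide adds to C2 and expels the secondary amine, giving A3, 7-hydroxy-3-[8-methoxy-5-(methoxymethoxy)-2,2-dimethyl-2H-chromen-6-yl]-4H-chromen-4-one.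
- For: enamine acylation is classical chemistry, no directing halogen has to be removed, and one acid step after the key step finishes the synthesis. On precedent and on the number of steps after the key step it is as strong as or stronger than the chosen route.
- Against: the enamine requires the arylacetaldehyde of the ring B/D unit, an electron-rich aldehyde that enolises, condenses with itself and oxidises readily. Reaching it from an aldehyde such as 13 takes a homologation whose usual last step is an acidic enol ether hydrolysis next to a MOM ether and a chromene. The acylation also sets free acid equivalents close to both.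
- Comparison: the chosen strategy works from a stable hydrogen-bonded enol made in one step from 13, forms both bonds of ring C in one neutral operation, and carries the C7 oxygen as a MOM ether that leaves together with the other one.

Key step: step 9

Remark on the chemistry: the ester group of 15 is lost as alkoxide in step 9, so its alkyl group is free to choose; ethyl is used because the ethyl ester is reached from 13 in one step with 14.
Remark on the chemistry: compounds 1, 8, 9 and 14 are taken as purchasable.

## Route

Step 1
Reactants: 1 hydroquinone
Product: 2 4-(methoxymethoxy)phenol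
Conditions: NaH (1.0 equiv), MOMCl (1.0 equiv), 1 (3 equiv), THF/DMF, 0 °C to rt
Reagents that add atoms: chloromethyl methyl ether, COCCl
Why: Williamson-type O-alkylation (MOM protection) of the monophenoxide; the excess of the cheap, water-soluble diol keeps the bis-ether low and is washed out with water.

Step 2
Reactants: 2 4-(methoxymethoxy)phenol
Product: 3 2-chloro-4-(methoxymethoxy)phenol
Conditions: NCS (1.0 equiv), i-Pr2NH (10 mol %), CH2Cl2, 0 °C to rt
Reagents that add atoms: N-chlorosuccinimide, O=C1CCC(=O)N1Cl
Why: Electrophilic aromatic chlorination; the free hydroxyl is the stronger activator and its para position is blocked, so substitution goes ortho to OH, and the neutral by-product spares the MOM ether.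

Step 3
Reactants: 3 2-chloro-4-(methoxymethoxy)phenol
Product: 4 2-bromo-6-chloro-4-(methoxymethoxy)phenol
Conditions: NBS (1.0 equiv), i-Pr2NH (10 mol %), CH2Cl2, 0 °C
Reagents that add atoms: N-bromosuccinimide, O=C1CCC(=O)N1Br
Why: Electrophilic aromatic bromination at the only remaining position ortho to the hydroxyl.

Step 4
Reactants: 4 2-bromo-6-chloro-4-(methoxymethoxy)phenol
Product: 7 2-chloro-4-(methoxymethoxy)-6-(trimethylsilyl)phenyl trifluoromethanesulfonate, via silyl ether 5 (not isolated), via lithium phenolate 6 (not isolated)
Conditions: HMDS, THF, 65 °C, then evaporation; n-BuLi (1.1 equiv), THF, –78 °C; Tf2O, –78 °C to rt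
Reagents that add atoms: hexamethyldisilazane, C[Si](C)(C)N[Si](C)(C)C; trifluoromethanesulfonic anhydride, O=S(=O)(OS(=O)(=O)C(F)(F)F)C(F)(F)F
Why: O-silylation, bromine–lithium exchange with anionic 1,3-shift of silicon from oxygen to carbon (retro-Brook rearrangement), then O-triflation, the standard entry to ortho-silylaryl triflates; the lithiated carbon has no leaving group beside it (chlorine is meta to it), and exchange at –78 °C should be faster than lithiation next to the MOM ether.

Step 5
Reactants: 8 2,4-dihydroxy-5-methoxybenzaldehyde; 9 3-chloro-3-methylbut-1-yne
Product: 10 2-hydroxy-5-methoxy-4-[(2-methylbut-3-yn-2-yl)oxy]benzaldehyde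
Conditions: K2CO3, KI, CuI (cat.), acetone, 56 °C
Reagents that add atoms: none
Why: Propargylic O-alkylation of a phenoxide (Williamson type, with CuI helping the tertiary chloride to ionise); the 4-OH is the more acidic one (para to the aldehyde) and is free, whereas the 2-OH is tied up in a hydrogen bond to the aldehyde.

Step 6
Reactants: 10 2-hydroxy-5-methoxy-4-[(2-methylbut-3-yn-2-yl)oxy]benzaldehyde
Product: 12 5-hydroxy-8-methoxy-2,2-dimethyl-2H-chromene-6-carbaldehyde, via allenylphenol 11 (not isolated)
Conditions: PhNEt2, 180 °C
Reagents that add atoms: none
Why: Aromatic propargyl Claisen rearrangement to the only free ortho carbon (the other one bears the methoxy group), then 1,5-hydrogen shift and oxa-6π electrocyclisation close ring D; the chelated 2-OH keeps its proton, so the ring oxygen is the former ether oxygen.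

Step 7
Reactants: 12 5-hydroxy-8-methoxy-2,2-dimethyl-2H-chromene-6-carbaldehyde
Product: 13 8-methoxy-5-(methoxymethoxy)-2,2-dimethyl-2H-chromene-6-carbaldehyde
Conditions: NaH, MOMCl, DMF, 0 °C to rt
Reagents that add atoms: chloromethyl methyl ether, COCCl
Why: Williamson-type MOM protection; full deprotonation with NaH overcomes the hydrogen bond of the phenol to the aldehyde.

Step 8
Reactants: 13 8-methoxy-5-(methoxymethoxy)-2,2-dimethyl-2H-chromene-6-carbaldehyde; 14 ethyl diazoacetate
Product: 15 ethyl (Z)-3-hydroxy-2-[8-methoxy-5-(methoxymethoxy)-2,2-dimethyl-2H-chromen-6-yl]prop-2-enoate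
Conditions: HBF4·OEt2 (10 mol %), CH2Cl2, –78 °C
Reagents that add atoms: none
Why: Acid-catalysed addition of the diazo ester to the aldehyde followed by 1,2-aryl shift with loss of N2, a semipinacol-type homologation known to turn aryl aldehydes into 3-hydroxy-2-arylacrylates; ring B, with oxygen ortho and para to the migrating carbon, should migrate in preference to hydride, and the product rests as the hydrogen-bonded (Z)-enol.

Step 9
Reactants: 15 ethyl (Z)-3-hydroxy-2-[8-methoxy-5-(methoxymethoxy)-2,2-dimethyl-2H-chromen-6-yl]prop-2-enoate; 7 2-chloro-4-(methoxymethoxy)-6-(trimethylsilyl)phenyl trifluoromethanesulfonate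
Product: 17 5-chloro-3-[8-methoxy-5-(methoxymethoxy)-2,2-dimethyl-2H-chromen-6-yl]-7-(methoxymethoxy)-4H-chromen-4-one, via aryne 16 (not isolated)
Conditions: CsF (4 equiv), THF, 65 °C, slow addition of 7 (1.5 equiv)
Reagents that add atoms: none
Why: Proposed new method: fluoride takes the enol proton of 15 and, by attack on silicon, releases aryne 16 from 7 with loss of triflate; the enolate oxygen of the former formyl group adds to the aryne carbon remote from chlorine (the future C8a), and the aryl anion that appears at C4a attacks the ethyl ester and expels ethoxide, so that O1–C8a and C4–C4a form in one operation. The closest known reactions are the fluoride-mediated annulation of salicylate esters with arynes to xanthones and the insertion of arynes into β-dicarbonyl compounds; the enol oxygen of a formylacetate has not been used in this role. Ring C closes by a 6-exo-trig acyl substitution. No stereocenter is formed. Site selectivity on the aryne comes from the chlorine: it distorts the triple bond so that the distal carbon is the more linear and electrophilic one, and it stabilises by induction the negative charge that develops next to it, which outweighs the weaker, opposite pull of the ether oxygen at C7. Attack through oxygen and not through the α-carbon is expected because that carbon already carries ring B with its ortho MOM ether and would have to become quaternary. Ring closure needs the new aryl ether oxygen and the ester cis on the double bond; in THF the enolate should stay a chelated, U-shaped ion pair with Cs+, and the weakly polar medium should also favour intramolecular acylation over protonation of the aryl anion or loss of chloride from it.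

Step 10
Reactants: 17 5-chloro-3-[8-methoxy-5-(methoxymethoxy)-2,2-dimethyl-2H-chromen-6-yl]-7-(methoxymethoxy)-4H-chromen-4-one
Product: 18 3-[8-methoxy-5-(methoxymethoxy)-2,2-dimethyl-2H-chromen-6-yl]-7-(methoxymethoxy)-4H-chromen-4-one
Conditions: Pd(OAc)2 (5 mol %), XPhos (10 mol %), HCO2Na (3 equiv), DMF, 80 °C
Reagents that add atoms: none
Why: Palladium-catalysed hydrodehalogenation: zerovalent palladium inserts into the C5–Cl bond, which the peri carbonyl activates, formate replaces chloride and loses CO2, and reductive elimination forms C–H; a ligated homogeneous catalyst with formate, rather than H2 on a metal surface, should leave the chromene and chromone double bonds alone.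

Step 11
Reactants: 18 3-[8-methoxy-5-(methoxymethoxy)-2,2-dimethyl-2H-chromen-6-yl]-7-(methoxymethoxy)-4H-chromen-4-one
Product: 19 7-hydroxy-3-(5-hydroxy-8-methoxy-2,2-dimethyl-2H-chromen-6-yl)-4H-chromen-4-one
Conditions: HCl (1 M) in MeOH/THF, 45 °C, N2
Reagents that add atoms: none
Why: Acid-catalysed acetal exchange (MOM cleavage) frees both phenols while dimethoxymethane forms; dilute acid at mild temperature under N2 should stay short of adding methanol to the chromene double bond or oxidising the hydroquinone monoether.

## Compound list

1 | hydroquinone (benzene-1,4-diol) | Oc1ccc(O)cc1 | starting material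
2 | 4-(methoxymethoxy)phenol | COCOc1ccc(O)cc1 | intermediate
3 | 2-chloro-4-(methoxymethoxy)phenol | COCOc1ccc(O)c(Cl)c1 | intermediate
4 | 2-bromo-6-chloro-4-(methoxymethoxy)phenol | COCOc1cc(Cl)c(O)c(Br)c1 | intermediate
5 | [2-bromo-6-chloro-4-(methoxymethoxy)phenoxy]trimethylsilane | COCOc1cc(Cl)c(O[Si](C)(C)C)c(Br)c1 | intermediate
6 | lithium 2-chloro-4-(methoxymethoxy)-6-(trimethylsilyl)phenolate | [Li+].COCOc1cc(Cl)c([O-])c([Si](C)(C)C)c1 | intermediate
7 | 2-chloro-4-(methoxymethoxy)-6-(trimethylsilyl)phenyl trifluoromethanesulfonate | COCOc1cc(Cl)c(OS(=O)(=O)C(F)(F)F)c([Si](C)(C)C)c1 | intermediate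
8 | 2,4-dihydroxy-5-methoxybenzaldehyde | COc1cc(C=O)c(O)cc1O | starting material
9 | 3-chloro-3-methylbut-1-yne | C#CC(C)(C)Cl | starting material
10 | 2-hydroxy-5-methoxy-4-[(2-methylbut-3-yn-2-yl)oxy]benzaldehyde | COc1cc(C=O)c(O)cc1OC(C)(C)C#C | intermediate
11 | 2,4-dihydroxy-5-methoxy-3-(3-methylbuta-1,2-dien-1-yl)benzaldehyde | COc1cc(C=O)c(O)c(C=C=C(C)C)c1O | intermediate
12 | 5-hydroxy-8-methoxy-2,2-dimethyl-2H-chromene-6-carbaldehyde | COc1cc(C=O)c(O)c2C=CC(C)(C)Oc12 | intermediate
13 | 8-methoxy-5-(methoxymethoxy)-2,2-dimethyl-2H-chromene-6-carbaldehyde | COCOc1c(C=O)cc(OC)c2OC(C)(C)C=Cc12 | intermediate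
14 | ethyl diazoacetate | CCOC(=O)C=[N+]=[N-] | starting material
15 | ethyl (Z)-3-hydroxy-2-[8-methoxy-5-(methoxymethoxy)-2,2-dimethyl-2H-chromen-6-yl]prop-2-enoate | CCOC(=O)/C(=C\O)c1cc(OC)c2OC(C)(C)C=Cc2c1OCOC | intermediate
16 | 3-chloro-5-(methoxymethoxy)-1,2-didehydrobenzene (3-chloro-5-(methoxymethoxy)benzyne) | COCOC1=CC#CC(Cl)=C1 | intermediate
17 | 5-chloro-3-[8-methoxy-5-(methoxymethoxy)-2,2-dimethyl-2H-chromen-6-yl]-7-(methoxymethoxy)-4H-chromen-4-one | COCOc1cc(Cl)c2c(c1)occ(-c1cc(OC)c3OC(C)(C)C=Cc3c1OCOC)c2=O | intermediate
18 | 3-[8-methoxy-5-(methoxymethoxy)-2,2-dimethyl-2H-chromen-6-yl]-7-(methoxymethoxy)-4H-chromen-4-one | COCOc1ccc2c(c1)occ(-c1cc(OC)c3OC(C)(C)C=Cc3c1OCOC)c2=O | intermediate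
19 | 7-hydroxy-3-(5-hydroxy-8-methoxy-2,2-dimethyl-2H-chromen-6-yl)-4H-chromen-4-one | COc1cc(-c2coc3cc(O)ccc3c2=O)c(O)c2c1OC(C)(C)C=C2 | target

## Step count and least certain steps

Total step count: 11 (steps 1–4 for the ring A partner, steps 5–8 for the ring B/D partner, steps 9–11 after their union).
Longest linear sequence: 7 steps (either branch: four steps to the coupling partner, then steps 9, 10 and 11).

Step 9 (key step, proposed new method). Several things can go wrong:
- the ambident enolate may attack the aryne through carbon, which leads to insertion into the bond between the α-carbon and the formyl group;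
- the aryl anion may be protonated before it closes ring C;
- O-arylation may occur from the extended form of the enolate, which leaves the anion trans to the ester and out of reach;
- chloride may be lost from the ortho-chloroaryl anion.

The fallback uses the known chalcone route to isoflavones, sets out from aldehyde 13 and comes back at the target 19. Commercial 1-(2,4-dihydroxyphenyl)ethan-1-one is protected at the non-chelated hydroxyl (MOMCl, K2CO3, acetone) to give 1-[2-hydroxy-4-(methoxymethoxy)phenyl]ethan-1-one F1. Claisen–Schmidt condensation of F1 with 13 (KOH, EtOH, rt) gives the chalcone (E)-1-[2-hydroxy-4-(methoxymethoxy)phenyl]-3-[8-methoxy-5-(methoxymethoxy)-2,2-dimethyl-2H-chromen-6-yl]prop-2-en-1-one F2. Oxidative 1,2-migration of the electron-rich ring B with Tl(NO3)3·3H2O (trivalent thallium) in MeOH/HC(OMe)3 gives the racemic acetal 1-[2-hydroxy-4-(methoxymethoxy)phenyl]-3,3-dimethoxy-2-[8-methoxy-5-(methoxymethoxy)-2,2-dimethyl-2H-chromen-6-yl]propan-1-one F3. Methanolic HCl then closes ring C with loss of methanol and removes both MOM groups to give 19. The chromene double bond is the weak point of this fallback and is expected to be less reactive toward the thallium salt than the enone.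

Step 8. The Brønsted acid may cleave the MOM ether or protonate the chromene double bond, and hydride may migrate instead of ring B, which would give the isomeric β-keto ester. The fallback is base-only; it sets out from 13 and comes back at 15. Addition of the trichloromethyl anion (CHCl3, KOH, DMF, 0 °C) gives 2,2,2-trichloro-1-[8-methoxy-5-(methoxymethoxy)-2,2-dimethyl-2H-chromen-6-yl]ethan-1-ol F4. Reductive Jocic-type homologation (NaBH4, NaOH, t-BuOH, 55 °C) passes through the dichloroepoxide, which hydride opens at the benzylic carbon, and gives 2-[8-methoxy-5-(methoxymethoxy)-2,2-dimethyl-2H-chromen-6-yl]acetic acid F5. Alkylation (EtI, K2CO3, DMF) gives ethyl 2-[8-methoxy-5-(methoxymethoxy)-2,2-dimethyl-2H-chromen-6-yl]acetate F6, and Claisen formylation (HCO2Et, NaH, THF, then aqueous NH4Cl) gives 15.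

Step 10. The Pd–H species may reduce the chromone C2=C3 bond by conjugate transfer hydrogenation or the chromene C3=C4 bond, or oxidative addition into the hindered peri C–Cl bond may be slow. The fallback avoids any hydride donor; it sets out from 17 and comes back at 18. Miyaura borylation (Pd(OAc)2, XPhos, bis(pinacolato)diboron, KOAc, dioxane, 100 °C) gives 3-[8-methoxy-5-(methoxymethoxy)-2,2-dimethyl-2H-chromen-6-yl]-7-(methoxymethoxy)-5-(4,4,5,5-tetramethyl-1,3,2-dioxaborolan-2-yl)-4H-chromen-4-one F7. Base-mediated protodeboronation of this ortho-acyl arylboronate (K3PO4, H2O/dioxane, 90 °C) then gives 18.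

Step 4. Butyllithium may remove the ring proton between chlorine and the MOM ether instead of exchanging bromine, the silyl shift from oxygen to carbon may stay incomplete, or the hindered phenolate may resist triflation. The fallback forms the C–Si bond by intermolecular trapping and triflates an isolated phenol; it sets out from 4 and comes back at 7. Two equivalents of n-BuLi (THF, –78 °C) give the O,C-dilithiated species, in which the phenoxide lowers the acidity of the ring protons. Me3SiCl then gives [2-chloro-4-(methoxymethoxy)-6-(trimethylsilyl)phenoxy]trimethylsilane F8. Mild methanolysis (K2CO3, MeOH, 0 °C) cleaves only the O–Si bond and gives 2-chloro-4-(methoxymethoxy)-6-(trimethylsilyl)phenol F9, which is purified and triflated with N-phenylbis(trifluoromethanesulfonimide) and Cs2CO3 in MeCN to give 7.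

## Further compounds

F1 | step 9 | 1-[2-hydroxy-4-(methoxymethoxy)phenyl]ethan-1-one | COCOc1ccc(C(C)=O)c(O)c1
F2 | step 9 | (E)-1-[2-hydroxy-4-(methoxymethoxy)phenyl]-3-[8-methoxy-5-(methoxymethoxy)-2,2-dimethyl-2H-chromen-6-yl]prop-2-en-1-one | COCOc1ccc(C(=O)/C=C/c2cc(OC)c3OC(C)(C)C=Cc3c2OCOC)c(O)c1
F3 | step 9 | 1-[2-hydroxy-4-(methoxymethoxy)phenyl]-3,3-dimethoxy-2-[8-methoxy-5-(methoxymethoxy)-2,2-dimethyl-2H-chromen-6-yl]propan-1-one (racemic) | COCOc1ccc(C(=O)C(C(OC)OC)c2cc(OC)c3OC(C)(C)C=Cc3c2OCOC)c(O)c1
F4 | step 8 | 2,2,2-trichloro-1-[8-methoxy-5-(methoxymethoxy)-2,2-dimethyl-2H-chromen-6-yl]ethan-1-ol (racemic) | COCOc1c(C(O)C(Cl)(Cl)Cl)cc(OC)c2OC(C)(C)C=Cc12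
F5 | step 8 | 2-[8-methoxy-5-(methoxymethoxy)-2,2-dimethyl-2H-chromen-6-yl]acetic acid | COCOc1c(CC(=O)O)cc(OC)c2OC(C)(C)C=Cc12
F6 | step 8 | ethyl 2-[8-methoxy-5-(methoxymethoxy)-2,2-dimethyl-2H-chromen-6-yl]acetate | CCOC(=O)Cc1cc(OC)c2OC(C)(C)C=Cc2c1OCOC
F7 | step 10 | 3-[8-methoxy-5-(methoxymethoxy)-2,2-dimethyl-2H-chromen-6-yl]-7-(methoxymethoxy)-5-(4,4,5,5-tetramethyl-1,3,2-dioxaborolan-2-yl)-4H-chromen-4-one | COCOc1cc(B4OC(C)(C)C(C)(C)O4)c2c(c1)occ(-c1cc(OC)c3OC(C)(C)C=Cc3c1OCOC)c2=O
F8 | step 4 | [2-chloro-4-(methoxymethoxy)-6-(trimethylsilyl)phenoxy]trimethylsilane | COCOc1cc(Cl)c(O[Si](C)(C)C)c([Si](C)(C)C)c1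
F9 | step 4 | 2-chloro-4-(methoxymethoxy)-6-(trimethylsilyl)phenol | COCOc1cc(Cl)c(O)c([Si](C)(C)C)c1
A1 | alternative 1 | 3-[4-hydroxy-5-methoxy-3-(3-methylbut-2-en-1-yl)-2-(triisopropylsilyloxy)phenyl]-7-(triisopropylsilyloxy)-4H-chromen-4-one | COc1cc(-c2coc3cc(O[Si](C(C)C)(C(C)C)C(C)C)ccc3c2=O)c(O[Si](C(C)C)(C(C)C)C(C)C)c(CC=C(C)C)c1O
A2 | alternative 2 | 7-[(tert-butyldimethylsilyl)oxy]-3-(5-hydroxy-8-methoxy-2,2-dimethylchroman-6-yl)-4H-chromen-4-one | COc1cc(-c2coc3cc(O[Si](C)(C)C(C)(C)C)ccc3c2=O)c(O)c2c1OC(C)(C)CC2
A3 | alternative 3 | 7-hydroxy-3-[8-methoxy-5-(methoxymethoxy)-2,2-dimethyl-2H-chromen-6-yl]-4H-chromen-4-one | COCOc1c(-c2coc3cc(O)ccc3c2=O)cc(OC)c2OC(C)(C)C=Cc12
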